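The numbers of this flask are those of an exercise; the flask was simulated.

Which flask makes more target in 15 s, the warm red one or the cool violet one?

| setting | red | violet |
|---|---|---|
| starting material | 10 mM | 10 mM |
| partner | 0.900 equiv | 0.900 equiv |
| second substrate | 1.00 equiv | 1.00 equiv |
| free catalyst | 0.13 mol% | 0.13 mol% |
| added ligand | 21 µM | 21 µM |
| temperature | 25 °C | 10 °C |
| time | 15 s | 15 s |

    free catalyst + added ligand ⇌ idle complex, settled at all times (K1 = 1.6 × 10⁶ /M, ΔH1 = 12.0 kJ/mol)
    free catalyst → spent catalyst (k2 = 0.142 /s, Ea2 = 73.0 kJ/mol)
    starting material + partner + free catalyst → free catalyst + target (k3 = 4.88 × 10⁶ /M²/s, Ea3 = 12.0 kJ/mol)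
    second substrate + partner + free catalyst → free catalyst + second product (k4 = 7.69 × 10⁶ /M²/s, Ea4 = 9.00 kJ/mol)
    (constants at 25 °C)

* the flask with the highest amount of target, in percent of the starting material charged ("all alike" if they lie within 1.5 percentage points) (red / violet / all alike)
* final target, as a percentage of the starting material charged, in red
* final target, as a percentage of the starting material charged, in violet

- the constants hold at 25 °C; other temperatures follow from the activation energies and enthalpies

*What actually works in this flask?*

Not the whole 13.0 µM charged. Added ligand stands at 21 µM, and binding is fast, so I take it as settled and reckon with what it leaves free. Call that free catalyst C. The root of the tight-binding quadratic, with binding constant K = 1.6 × 10⁶ /M, gives C = 0.857 µM in red.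

*And in violet?*

Binding takes up heat, so cooling lowers K to 1.24 × 10⁶ /M, and C rises to 1.06 µM.

*So violet runs faster?*

No, since the target step slows by a factor of 1.3 while C grows by only 1.24. What counts is the working constant W, the target step's rate constant times the free catalyst left by the balance, a pseudo-second-order constant on starting material and partner. It is 4.18 /M/s in red and 4.02 /M/s in violet, nearly equal, because the binding enthalpy matches the activation energy of the target step.

*How much target, then?*

Let w be minus the logarithm of the fraction of starting material remaining, so w grows at W times partner. The same logarithm for second substrate grows s times as fast, with selectivity factor s = 1.58 in red and 1.68 in violet. Holding W constant and taking partner to fall in a straight line with w, I get w = 0.280 in red and 0.269 in violet. That makes target 24.4% in red and 23.6% in violet.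

*But the catalyst dies, and that step speeds up by a factor of 4.8 from violet to red. What then?*

Holding C at its starting value, red loses 14.0% of the charge by the asked time, more than the 3.66% lost in violet. My figures leave that out, and it works against red. I have not sized its effect on target. But red's lead is 0.80 percentage points, inside the margin, and a shift against red eats into that lead first, so I commit to alike.

The forecast also says all alike, with 24.8% in red and 24.9% in violet. On the dying catalyst it says: “The idle complex acts as a reservoir, releasing catalyst as free catalyst dies.” Its figures stand above mine and put violet slightly ahead, where mine put red ahead.

The simulation gives 24.8% in red and 25.1% in violet: all alike.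

Neither flask has come to rest at 15 s: red still holds 32% of its partner, violet 29%. Violet's free catalyst at 7.50 s, 7.88% of the charge, gives W = 3.87 /M/s, close to 4.02 /M/s. The neighbour like violet with 0.084 mM of added ligand has W = 0.551 /M/s; the same straight-line reckoning with violet's s gives 6.46% target, and that flask stood at 6.46%. Left to 150 s, partner falls to 1.19% in red and 0.0969% in violet, and target rises to 37.1% in red and 36.5% in violet.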